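**Retrosynthetic overview**

- Ring A is cut at the bond between the ring carbon that bears chain C7 and the hydroxyl carbon flanked by that carbon and the acyl carbon. The methoxy, acyl and this hydroxyl carbon of ring A map onto C4 (OMe), C3 (acyl) and C2 (lactone C=O) of a 3-acyl-4-methoxy-2-pyranone; the other hydroxyl carbon is pyranone C6, and the C7-bearing carbon is the CH2 on pyranone C6, which already carries the (S)-diarylmethine. (Chain C1–C7 runs from the CH2 on ring D through carbinol C3 and alkene C5=C6 to C7; ring B is the enone aryl, ring C the aryl on C7.)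
- The pyranone comes from a 3,5-dioxo ester (acetoacetate dianion plus Weinreb amide), followed by acetylation at pyranone C3, aldol condensation with the ring B aldehyde and O-methylation.
- The amide comes from an (S)-3-arylpent-4-enoate and an (S)-homoallyl silyl ether joined by cross-metathesis (chain C5=C6). Chain C7 is set by iridium-catalysed allylic alkylation of the ring C cinnamyl carbonate with dimethyl malonate; chain C3 is set by allylboration.
- Ring order: rings B, C and D are bought; the pyranone is the only ring made on the way; ring A is formed last from it, and deprotection ends the route.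

Key step: step 18

Abbreviations: MOM = CH2OCH3; TBS = Si(CH3)2C(CH3)3; Q = (2S,3E,6S)-6-(TBS-oxy)-2,8-bis[4-(methoxymethoxy)phenyl]oct-3-en-1-yl; L = (Sa)-(1,1'-binaphthalene-2,2'-diyl) N,N-bis[(S)-1-phenylethyl]phosphoramidite.

Assumption: the (Sa,S,S) ligand L is taken to direct malonate to the face of the allyl unit that gives (R)-6; should the sense prove opposite, the mirror-image ligand is used and nothing else changes.

**Route**

Step 1
Reactants: 1 methyl (E)-3-(4-hydroxyphenyl)prop-2-enoate
Product: 2 methyl (E)-3-[4-(methoxymethoxy)phenyl]prop-2-enoate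
Conditions: MOMCl, iPr2NEt, CH2Cl2, 0 °C to rt
Reagents that add atoms: chloromethyl methyl ether (MOMCl), COCCl
Why: O-alkylation of the phenol by the α-chloro ether (Williamson-type acetal formation) should protect the future ring C phenol without touching the enoate.

Step 2
Reactants: 2 methyl (E)-3-[4-(methoxymethoxy)phenyl]prop-2-enoate
Product: 3 (E)-3-[4-(methoxymethoxy)phenyl]prop-2-en-1-ol
Conditions: iBu2AlH (2.5 equiv), CH2Cl2, −78 to −20 °C; aq. potassium sodium tartrate
Reagents that add atoms: none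
Why: iBu2AlH reduces a conjugated ester 1,2 to the allylic alcohol at low temperature and leaves the alkene and the MOM acetal alone.

Step 3
Reactants: 3 (E)-3-[4-(methoxymethoxy)phenyl]prop-2-en-1-ol
Product: 4 (E)-3-[4-(methoxymethoxy)phenyl]prop-2-en-1-yl methyl carbonate
Conditions: ClCO2Me, pyridine, CH2Cl2, 0 °C
Reagents that add atoms: methyl chloroformate, COC(=O)Cl
Why: Acylation of the primary allylic alcohol gives the linear methyl carbonate, the leaving group that the iridium catalyst ionises and that supplies methoxide as the base.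

Step 4
Reactants: 4 (E)-3-[4-(methoxymethoxy)phenyl]prop-2-en-1-yl methyl carbonate; 5 dimethyl malonate
Product: 6 dimethyl 2-{(1R)-1-[4-(methoxymethoxy)phenyl]prop-2-en-1-yl}propanedioate
Conditions: [Ir(cod)Cl]2 (2 mol %), L (4 mol %), TBD (8 mol %), THF, rt to 50 °C
Reagents that add atoms: none
Why: Iridium-catalysed asymmetric allylic alkylation: the cyclometalated iridium species formed from [Ir(cod)Cl]2 and L ionises the carbonate, malonate (deprotonated by the released methoxide) attacks the aryl-bearing allyl terminus, and the ligand fixes the face of attack so that the future chain C7 is set as (R)-6 with the branched regiochemistry typical of this catalyst.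

Step 5
Reactants: 6 dimethyl 2-{(1R)-1-[4-(methoxymethoxy)phenyl]prop-2-en-1-yl}propanedioate
Product: 7 methyl (3S)-3-[4-(methoxymethoxy)phenyl]pent-4-enoate
Conditions: NaCl, H2O, DMSO, 150 °C
Reagents that add atoms: none
Why: Krapcho dealkoxycarbonylation removes one ester under near-neutral conditions; the stereocentre is not α to a carbonyl and is untouched, its descriptor changing from R to S only because CH2CO2Me ranks below vinyl.

Step 6
Reactants: 8 methyl 3-(4-hydroxyphenyl)propanoate
Product: 9 methyl 3-[4-(methoxymethoxy)phenyl]propanoate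
Conditions: MOMCl, iPr2NEt, CH2Cl2, 0 °C to rt
Reagents that add atoms: chloromethyl methyl ether (MOMCl), COCCl
Why: The same phenol O-alkylation as in step 1 protects the future ring D phenol.

Step 7
Reactants: 9 methyl 3-[4-(methoxymethoxy)phenyl]propanoate
Product: 10 3-[4-(methoxymethoxy)phenyl]propanal
Conditions: iBu2AlH (1.1 equiv), CH2Cl2, −78 °C; MeOH, then aq. potassium sodium tartrate
Reagents that add atoms: none
Why: At −78 °C the aluminium hemiacetal from one hydride transfer is stable, so the ester should stop at the aldehyde on work-up.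

Step 8
Reactants: 10 3-[4-(methoxymethoxy)phenyl]propanal
Product: 11 (3S)-1-[4-(methoxymethoxy)phenyl]hex-5-en-3-ol
Conditions: (+)-Ipc2BOMe [from (−)-α-pinene], allylMgBr, Et2O, 0 °C to rt; then 10, −78 °C; NaOH, H2O2, rt
Reagents that add atoms: allylmagnesium bromide, C=CC[Mg]Br
Why: Brown allylboration through a chair Zimmerman–Traxler transition state; the isopinocampheyl groups of the (−)-α-pinene series deliver the allyl group to the Re face of the aldehyde, which sets chain C3 as S.

Step 9
Reactants: 11 (3S)-1-[4-(methoxymethoxy)phenyl]hex-5-en-3-ol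
Product: 12 tert-butyl{[(3S)-1-[4-(methoxymethoxy)phenyl]hex-5-en-3-yl]oxy}dimethylsilane
Conditions: TBSCl, imidazole, DMF, rt
Reagents that add atoms: tert-butyldimethylsilyl chloride (TBSCl), CC(C)(C)[Si](C)(C)Cl
Why: Imidazole-promoted silylation of the secondary alcohol gives a base-stable ether that survives every step up to the final acid treatment.

Step 10
Reactants: 7 methyl (3S)-3-[4-(methoxymethoxy)phenyl]pent-4-enoate; 12 tert-butyl{[(3S)-1-[4-(methoxymethoxy)phenyl]hex-5-en-3-yl]oxy}dimethylsilane (2 equiv)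
Product: 13 methyl (3S,4E,7S)-7-(TBS-oxy)-3,9-bis[4-(methoxymethoxy)phenyl]non-4-enoate
Conditions: second-generation Hoveyda–Grubbs catalyst (5 mol %), 1,4-benzoquinone (10 mol %), CH2Cl2, 40 °C
Reagents that add atoms: none
Why: Olefin cross-metathesis: the allylically branched alkene of 7 homodimerises slowly, so excess 12 should drive the cross product, with the E-alkene favoured thermodynamically; benzoquinone suppresses ruthenium-hydride alkene migration that would erase chain C7.

Step 11
Reactants: 13 methyl (3S,4E,7S)-7-(TBS-oxy)-3,9-bis[4-(methoxymethoxy)phenyl]non-4-enoate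
Product: 14 (3S,4E,7S)-7-(TBS-oxy)-N-methoxy-N-methyl-3,9-bis[4-(methoxymethoxy)phenyl]non-4-enamide
Conditions: MeNH(OMe)·HCl, iPrMgCl, THF, −20 to 0 °C
Reagents that add atoms: N,O-dimethylhydroxylamine hydrochloride, CNOC.Cl
Why: The chloromagnesium amide of N,O-dimethylhydroxylamine converts the ester into the Weinreb amide (aminolysis), a clean acyl donor for the next step.

Step 12
Reactants: 14 (3S,4E,7S)-7-(TBS-oxy)-N-methoxy-N-methyl-3,9-bis[4-(methoxymethoxy)phenyl]non-4-enamide; 15 methyl acetoacetate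
Product: 16 methyl (7S,8E,11S)-11-(TBS-oxy)-7,13-bis[4-(methoxymethoxy)phenyl]-3,5-dioxotridec-8-enoate
Conditions: 15 (2.5 equiv), LiN(iPr)2 (5 equiv), THF, 0 °C; then 14, −78 to 0 °C; aq. NH4Cl
Reagents that add atoms: none
Why: Claisen-type acylation of the terminal carbanion of the acetoacetate dianion by the Weinreb amide, whose chelated tetrahedral adduct is held until quench, should give the 3,5-dioxo ester without over-addition.

Step 13
Reactants: 16 methyl (7S,8E,11S)-11-(TBS-oxy)-7,13-bis[4-(methoxymethoxy)phenyl]-3,5-dioxotridec-8-enoate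
Product: 17 4-hydroxy-6-Q-2H-pyran-2-one
Conditions: DBU, toluene, 80 °C; aq. citric acid
Reagents that add atoms: none
Why: The enol oxygen of the 5-ketone attacks the ester (6-exo-trig enol lactonisation, loss of methanol) to give the 4-hydroxy-2-pyranone, a standard closure of 3,5-dioxo esters.

Step 14
Reactants: 17 4-hydroxy-6-Q-2H-pyran-2-one
Product: 19 3-acetyl-4-hydroxy-6-Q-2H-pyran-2-one, via O-acetyl enol ester 18 (not isolated)
Conditions: AcOH, DCC, DMAP (1.2 equiv), toluene, rt, then 60 °C
Reagents that add atoms: acetic acid, CC(=O)O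
Why: Steglich O-acylation gives enol ester 18, and DMAP then carries the acetyl group to pyranone C3 (Fries-type 1,3 O-to-C acyl shift) because the strongly acidic C-acyl tricarbonyl is the thermodynamic sink.

Step 15
Reactants: 20 4-hydroxybenzaldehyde
Product: 21 4-(methoxymethoxy)benzaldehyde
Conditions: MOMCl, iPr2NEt, CH2Cl2, 0 °C to rt
Reagents that add atoms: chloromethyl methyl ether (MOMCl), COCCl
Why: Phenol O-alkylation as in step 1 gives the protected ring B aldehyde.

Step 16
Reactants: 19 3-acetyl-4-hydroxy-6-Q-2H-pyran-2-one; 21 4-(methoxymethoxy)benzaldehyde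
Product: 22 4-hydroxy-3-{(E)-3-[4-(methoxymethoxy)phenyl]prop-2-enoyl}-6-Q-2H-pyran-2-one
Conditions: piperidine (0.3 equiv), CHCl3, reflux, 4 Å molecular sieves
Reagents that add atoms: none
Why: Amine-catalysed aldol condensation (Claisen–Schmidt type) of the 3-acetyl group with the non-enolisable aldehyde, with conjugation-driven dehydration, should give the E-enone; the hindered CH2 on pyranone C6 does not compete and chain C7 is not acidic.

Step 17
Reactants: 22 4-hydroxy-3-{(E)-3-[4-(methoxymethoxy)phenyl]prop-2-enoyl}-6-Q-2H-pyran-2-one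
Product: 23 4-methoxy-3-{(E)-3-[4-(methoxymethoxy)phenyl]prop-2-enoyl}-6-Q-2H-pyran-2-one
Conditions: Me2SO4, K2CO3, acetone, 56 °C
Reagents that add atoms: dimethyl sulfate, COS(=O)(=O)OC
Why: SN2 O-methylation of the tricarbonyl enolate at the oxygen on pyranone C4, the outcome known for 3-acyl-4-hydroxy-2-pyranones under these conditions, installs the future methoxy group of ring A.

Step 18
Reactants: 23 4-methoxy-3-{(E)-3-[4-(methoxymethoxy)phenyl]prop-2-enoyl}-6-Q-2H-pyran-2-one
Product: 25 (E)-1-{3-[(1S,2E,5S)-5-(TBS-oxy)-1,7-bis[4-(methoxymethoxy)phenyl]hept-2-en-1-yl]-2,4-dihydroxy-6-methoxyphenyl}-3-[4-(methoxymethoxy)phenyl]prop-2-en-1-one, via acyclic keto ester 24 (not isolated)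
Conditions: Mg(OMe)2 (5 equiv), MeOH–THF, 65 °C; aq. NH4Cl
Reagents that add atoms: none
Why: Proposed new method: methoxide adds to the lactone carbonyl (pyranone C2) of 23 and opens the ring to methyl ester 24, a push–pull β-methoxy enone ester in which pyranone C6 has become a ketone; the enolate of that ketone on the side of the CH2 that carries chain C7 then attacks the ester carbon, methoxide leaves and the trione tautomerises to the arene, so that the bond between this CH2 carbon and the former lactone carbonyl carbon closes ring A in a 6-exo-trig Dieckmann-type condensation driven by aromatisation. The closest known reactions are the alkoxide opening of 2-pyranones to 5-oxo enoates, the base-mediated closure of 5-oxo esters to cyclohexane-1,3-diones, and the Mg(OMe)2 Claisen recyclisation of 6-(2-oxoalkyl)-2-pyranones and triketo esters to acylphloroglucinols; what is new is that a carbon activated by a single carbonyl closes onto the ester released from a 3-acyl-4-methoxy-2-pyranone in one flask. No stereocentre is formed, and chain C7 keeps its S configuration because its hydrogen is β to the ketone of 24 and is never acidified. The step needs C-acylation by the ester rather than aldol addition of the same enolate to the cinnamoyl carbonyl (whose dehydration would also give an arene), retro-Claisen loss of the acyl group, or lasting attack of methoxide elsewhere. The substrate answers these as follows: attack at pyranone C4 only exchanges OMe for OMe; O-reclosure merely returns 23; the pyranone geometry places the ester cis to the ketone arm; the enone carbonyl is a cross-conjugated vinylogous ester carbonyl whose aldol adduct can aromatise only by losing hydroxide and otherwise reverts; and the enol ether at pyranone C4 leaves pyranone C3 without a stabilised carbanion for deacylation.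

Step 19
Reactants: 25 (E)-1-{3-[(1S,2E,5S)-5-(TBS-oxy)-1,7-bis[4-(methoxymethoxy)phenyl]hept-2-en-1-yl]-2,4-dihydroxy-6-methoxyphenyl}-3-[4-(methoxymethoxy)phenyl]prop-2-en-1-one
Product: 26 calyxin B, (E)-1-{2,4-dihydroxy-3-[(1S,2E,5S)-5-hydroxy-1,7-bis(4-hydroxyphenyl)hept-2-en-1-yl]-6-methoxyphenyl}-3-(4-hydroxyphenyl)prop-2-en-1-one
Conditions: HCl (1.25 M in MeOH), THF, 0 to 40 °C
Reagents that add atoms: none
Why: Methanolic HCl removes the three aryl MOM acetals by transacetalisation and solvolyses the secondary TBS ether in the same flask; chain C7, chain C3 and both E-alkenes are not touched, and the temperature is kept low so that the 2'-hydroxychalcone does not close to the flavanone.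

**Compound list**

1 | methyl (E)-3-(4-hydroxyphenyl)prop-2-enoate | COC(=O)/C=C/c1ccc(O)cc1 | starting material
2 | methyl (E)-3-[4-(methoxymethoxy)phenyl]prop-2-enoate | COC(=O)/C=C/c1ccc(OCOC)cc1 | intermediate
3 | (E)-3-[4-(methoxymethoxy)phenyl]prop-2-en-1-ol | OC/C=C/c1ccc(OCOC)cc1 | intermediate
4 | (E)-3-[4-(methoxymethoxy)phenyl]prop-2-en-1-yl methyl carbonate | COC(=O)OC/C=C/c1ccc(OCOC)cc1 | intermediate
5 | dimethyl malonate | COC(=O)CC(=O)OC | starting material
6 | dimethyl 2-{(1R)-1-[4-(methoxymethoxy)phenyl]prop-2-en-1-yl}propanedioate | COC(=O)C(C(=O)OC)[C@@H](C=C)c1ccc(OCOC)cc1 | intermediate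
7 | methyl (3S)-3-[4-(methoxymethoxy)phenyl]pent-4-enoate | COC(=O)C[C@@H](C=C)c1ccc(OCOC)cc1 | intermediate
8 | methyl 3-(4-hydroxyphenyl)propanoate | COC(=O)CCc1ccc(O)cc1 | starting material
9 | methyl 3-[4-(methoxymethoxy)phenyl]propanoate | COC(=O)CCc1ccc(OCOC)cc1 | intermediate
10 | 3-[4-(methoxymethoxy)phenyl]propanal | O=CCCc1ccc(OCOC)cc1 | intermediate
11 | (3S)-1-[4-(methoxymethoxy)phenyl]hex-5-en-3-ol | C=CC[C@@H](O)CCc1ccc(OCOC)cc1 | intermediate
12 | tert-butyl{[(3S)-1-[4-(methoxymethoxy)phenyl]hex-5-en-3-yl]oxy}dimethylsilane | C=CC[C@@H](O[Si](C)(C)C(C)(C)C)CCc1ccc(OCOC)cc1 | intermediate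
13 | methyl (3S,4E,7S)-7-(TBS-oxy)-3,9-bis[4-(methoxymethoxy)phenyl]non-4-enoate | COC(=O)C[C@@H](/C=C/C[C@@H](O[Si](C)(C)C(C)(C)C)CCc1ccc(OCOC)cc1)c1ccc(OCOC)cc1 | intermediate
14 | (3S,4E,7S)-7-(TBS-oxy)-N-methoxy-N-methyl-3,9-bis[4-(methoxymethoxy)phenyl]non-4-enamide | CON(C)C(=O)C[C@@H](/C=C/C[C@@H](O[Si](C)(C)C(C)(C)C)CCc1ccc(OCOC)cc1)c1ccc(OCOC)cc1 | intermediate
15 | methyl acetoacetate | COC(=O)CC(C)=O | starting material
16 | methyl (7S,8E,11S)-11-(TBS-oxy)-7,13-bis[4-(methoxymethoxy)phenyl]-3,5-dioxotridec-8-enoate | COC(=O)CC(=O)CC(=O)C[C@@H](/C=C/C[C@@H](O[Si](C)(C)C(C)(C)C)CCc1ccc(OCOC)cc1)c1ccc(OCOC)cc1 | intermediate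
17 | 4-hydroxy-6-Q-2H-pyran-2-one | Oc1cc(C[C@@H](/C=C/C[C@@H](O[Si](C)(C)C(C)(C)C)CCc2ccc(OCOC)cc2)c2ccc(OCOC)cc2)oc(=O)c1 | intermediate
18 | 2-oxo-6-Q-2H-pyran-4-yl acetate | CC(=O)Oc1cc(C[C@@H](/C=C/C[C@@H](O[Si](C)(C)C(C)(C)C)CCc2ccc(OCOC)cc2)c2ccc(OCOC)cc2)oc(=O)c1 | intermediate (not isolated)
19 | 3-acetyl-4-hydroxy-6-Q-2H-pyran-2-one | CC(=O)c1c(O)cc(C[C@@H](/C=C/C[C@@H](O[Si](C)(C)C(C)(C)C)CCc2ccc(OCOC)cc2)c2ccc(OCOC)cc2)oc1=O | intermediate
20 | 4-hydroxybenzaldehyde | O=Cc1ccc(O)cc1 | starting material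
21 | 4-(methoxymethoxy)benzaldehyde | O=Cc1ccc(OCOC)cc1 | intermediate
22 | 4-hydroxy-3-{(E)-3-[4-(methoxymethoxy)phenyl]prop-2-enoyl}-6-Q-2H-pyran-2-one | Oc1cc(C[C@@H](/C=C/C[C@@H](O[Si](C)(C)C(C)(C)C)CCc2ccc(OCOC)cc2)c2ccc(OCOC)cc2)oc(=O)c1C(=O)/C=C/c1ccc(OCOC)cc1 | intermediate
23 | 4-methoxy-3-{(E)-3-[4-(methoxymethoxy)phenyl]prop-2-enoyl}-6-Q-2H-pyran-2-one (key-step precursor) | COc1cc(C[C@@H](/C=C/C[C@@H](O[Si](C)(C)C(C)(C)C)CCc2ccc(OCOC)cc2)c2ccc(OCOC)cc2)oc(=O)c1C(=O)/C=C/c1ccc(OCOC)cc1 | intermediate
24 | methyl (2E,7S,8E,11S)-11-(TBS-oxy)-3-methoxy-7,13-bis[4-(methoxymethoxy)phenyl]-2-{(E)-3-[4-(methoxymethoxy)phenyl]prop-2-enoyl}-5-oxotrideca-2,8-dienoate (C2=C3 geometry as inherited from 23, labile) | COC(=O)/C(C(=O)/C=C/c1ccc(OCOC)cc1)=C(/OC)CC(=O)C[C@@H](/C=C/C[C@@H](O[Si](C)(C)C(C)(C)C)CCc1ccc(OCOC)cc1)c1ccc(OCOC)cc1 | intermediate (not isolated)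
25 | (E)-1-{3-[(1S,2E,5S)-5-(TBS-oxy)-1,7-bis[4-(methoxymethoxy)phenyl]hept-2-en-1-yl]-2,4-dihydroxy-6-methoxyphenyl}-3-[4-(methoxymethoxy)phenyl]prop-2-en-1-one (key-step product) | COc1cc(O)c([C@@H](/C=C/C[C@@H](O[Si](C)(C)C(C)(C)C)CCc2ccc(OCOC)cc2)c2ccc(OCOC)cc2)c(O)c1C(=O)/C=C/c1ccc(OCOC)cc1 | intermediate
26 | calyxin B, (E)-1-{2,4-dihydroxy-3-[(1S,2E,5S)-5-hydroxy-1,7-bis(4-hydroxyphenyl)hept-2-en-1-yl]-6-methoxyphenyl}-3-(4-hydroxyphenyl)prop-2-en-1-one | COc1cc(O)c([C@@H](/C=C/C[C@@H](O)CCc2ccc(O)cc2)c2ccc(O)cc2)c(O)c1C(=O)/C=C/c1ccc(O)cc1 | target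

**Step count and risks**

Total step count: 19. Longest linear sequence: 14 steps (steps 1–5, 10–14, 16–19).

Steps most likely to fail:

1. Step 18 (proposed new method). Several processes may defeat it. The opened ester may simply relactonise without C–C closure. The same enolate may close by aldol addition onto the cinnamoyl carbonyl and dehydrate. Methoxide may cleave the acyl group or add to the enone. Fallback, from 23 back to 25: the one-flask, reversible, chelate-controlled recyclisation is replaced by two separate known operations with an isolated intermediate. First, 23 is opened with NaOMe (1.1 equiv) in MeOH–THF at 0 °C (alkoxide methanolysis of a 2-pyranone) and the acyclic keto ester 24 is isolated after a pH 7 phosphate quench. Second, 24 is converted with LiN(SiMe3)2 (3 equiv) in THF at −78 to 0 °C into its dianion, whose terminal carbanion is the reactive site as in the γ-acylation of 1,3-dicarbonyl dianions. Dieckmann closure onto the ester, the classical 5-oxo ester to cyclohexane-1,3-dione ring closure, and tautomerisation on mild acidic work-up should then give 25. No compound outside the list is made (F0).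

2. Step 17. Alkylation may go to the wrong oxygen of the chelated tricarbonyl enol (the exocyclic enol oxygen or the lactone oxygen), or may be too slow against decomposition of the enone. Fallback, from 17 back to 23, with the order of methylation and acylation reversed. Pyranone 17 is methylated (Me2SO4, K2CO3, acetone), the clean, known O-methylation of simple 4-hydroxy-2-pyranones, to the acyl-free 4-methoxy-6-Q-2H-pyran-2-one F1. Electrophilic bromination at the enol-ether carbon, pyranone C3 (NBS, MeCN, 0 °C), then gives 3-bromo-4-methoxy-6-Q-2H-pyran-2-one F2. Separately, alcohol 3 is oxidised with MnO2 (CH2Cl2, rt) to (E)-3-[4-(methoxymethoxy)phenyl]prop-2-enal F3. Bromine–magnesium exchange of F2 with iPrMgCl·LiCl (THF, −40 °C) and 1,2-addition of the resulting pyranyl Grignard reagent to F3 gives the bis-allylic carbinol 3-{(E)-1-hydroxy-3-[4-(methoxymethoxy)phenyl]prop-2-en-1-yl}-4-methoxy-6-Q-2H-pyran-2-one F4 (both carbinol epimers). Oxidation of F4 with MnO2 (CH2Cl2, rt) gives 23.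

3. Step 19. Protic acid may close the 2'-hydroxychalcone to the flavanone by oxa-Michael addition, or MOM removal may stall before the product degrades. Fallback, from 25 back to 26, in two orthogonal non-protic stages. The three aryl MOM ethers are cleaved with TMSOTf and 2,2'-bipyridyl (CH2Cl2, 0 °C, then water), which should give calyxin B 3-O-tert-butyldimethylsilyl ether F5. Buffered fluoride (HF·pyridine, pyridine, THF, 0 °C) then removes the silyl ether to give 26.

Further compounds
F0 | step 18 | none | none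
F1 | step 17 | 4-methoxy-6-{(2S,3E,6S)-6-[(tert-butyldimethylsilyl)oxy]-2,8-bis[4-(methoxymethoxy)phenyl]oct-3-en-1-yl}-2H-pyran-2-one | COc1cc(C[C@@H](/C=C/C[C@@H](O[Si](C)(C)C(C)(C)C)CCc2ccc(OCOC)cc2)c2ccc(OCOC)cc2)oc(=O)c1
F2 | step 17 | 3-bromo-4-methoxy-6-{(2S,3E,6S)-6-[(tert-butyldimethylsilyl)oxy]-2,8-bis[4-(methoxymethoxy)phenyl]oct-3-en-1-yl}-2H-pyran-2-one | COc1cc(C[C@@H](/C=C/C[C@@H](O[Si](C)(C)C(C)(C)C)CCc2ccc(OCOC)cc2)c2ccc(OCOC)cc2)oc(=O)c1Br
F3 | step 17 | (E)-3-[4-(methoxymethoxy)phenyl]prop-2-enal | O=C/C=C/c1ccc(OCOC)cc1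
F4 | step 17 | 3-{(E)-1-hydroxy-3-[4-(methoxymethoxy)phenyl]prop-2-en-1-yl}-4-methoxy-6-{(2S,3E,6S)-6-[(tert-butyldimethylsilyl)oxy]-2,8-bis[4-(methoxymethoxy)phenyl]oct-3-en-1-yl}-2H-pyran-2-one (carbinol epimers) | COc1cc(C[C@@H](/C=C/C[C@@H](O[Si](C)(C)C(C)(C)C)CCc2ccc(OCOC)cc2)c2ccc(OCOC)cc2)oc(=O)c1C(O)/C=C/c1ccc(OCOC)cc1
F5 | step 19 | (E)-1-{3-[(1S,2E,5S)-5-[(tert-butyldimethylsilyl)oxy]-1,7-bis(4-hydroxyphenyl)hept-2-en-1-yl]-2,4-dihydroxy-6-methoxyphenyl}-3-(4-hydroxyphenyl)prop-2-en-1-one | COc1cc(O)c([C@@H](/C=C/C[C@@H](O[Si](C)(C)C(C)(C)C)CCc2ccc(O)cc2)c2ccc(O)cc2)c(O)c1C(=O)/C=C/c1ccc(O)cc1
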